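I took the racemic pool as zero. The free catalyst is single-handed and the racemization catalyst pulls the two substrates back together, which makes this a dynamic kinetic resolution. Its substrate excess eS should therefore stand off zero in proportion to the apparent first-order constant κ of the two substrates together.

| setting | spring | noon | flask |
|---|---|---|---|
| left-handed substrate | 0.020 M | 0.020 M | 0.020 M |
| right-handed substrate | 0.020 M | 0.020 M | 0.020 M |
| coupling partner | 3 equiv | 3 equiv | 3.00 equiv |
| free catalyst | 1 mol% | 1 mol% | 1 mol% |
| racemization catalyst | 2 mol% | 2 mol% | 2 mol% |
| added ligand | 0.49 mM | 0.33 mM | 0.49 mM |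
| remark | the very flask that is asked about, followed so far | run made earlier |  |
| time |  |  | 30 min |

| run | time / min | left-handed substrate / % | right-handed substrate / % |
|---|---|---|---|
| spring | 0.417 | 42.2 | 47.6 |
| spring | 1.33 | 34.1 | 37.5 |
| spring | 2.00 | 29.6 | 34.4 |
| spring | 3.00 | 23.6 | 28.6 |
| spring | 5.00 | 18.2 | 19.2 |
| spring | 6.00 | 13.6 | 18.1 |
| noon | 1.00 | 36.4 | 41.3 |
| noon | 1.50 | 30.6 | 38.1 |
| noon | 2.50 | 26.2 | 28.0 |
| noon | 4.00 | 19.0 | 23.1 |
| noon | 8.00 | 10.8 | 10.4 |
| noon | 12.0 | 7.5 | 6.3 |

(readings scatter by 1 percentage point)

- free catalyst is single-handed; left-handed substrate and right-handed substrate are mirror images of each other, charged as a racemate, each of them at the stated concentration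
- the earlier runs were read with a standard deviation of 1 percentage point
- an excess is the difference of the two amounts in percent of their sum
- an excess is below zero if the other one leads

- part of the left-handed substrate and right-handed substrate charged together that has reacted at 30 min
- excess of left-handed product over right-handed product in the product at 30 min
- excess of right-handed substrate over left-handed substrate among what is left of the two at 30 min

With e the excess of the two coupling constants and ρ the racemization constant, both held fixed, the balance of push and pull reads

eS = Gκ, with G = e/(2ρ).

I read G, the excess lag, from each run, pooling the readings: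

spring, 6 readings: eS = 6.95%, κ = 0.191 min⁻¹, G = 0.363 min

noon, first 5 readings: eS = 6.78%, κ = 0.194 min⁻¹, G = 0.350 min

So 0.49 mM and 0.33 mM of added ligand gave readings of G that lie close together. The readings of the spring run ended at 6.00 min with its gap still visible. The noon run went on to 12.0 min, where its late κ had sagged to 0.107 min⁻¹. There Gκ asks for a gap of just 0.54 percentage points, which the scatter of 1 point per reading hides.

If the flask still ran at that late κ, I reckoned eS = 3.88%; Gκ is proportional to κ, so this estimate holds for that κ. The forecast said c 94%, eP 40% and eS 3%, a little less than my eS, on the ground of an excess “which fades as coupling slows”.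

The flask gave c 97.5%, eP 42.6% and eS 3.64%.

    coupling partner + free catalyst + left-handed substrate → free catalyst + left-handed product (k = 1250 M⁻² s⁻¹)
    coupling partner + free catalyst + right-handed substrate → free catalyst + right-handed product (k = 449 M⁻² s⁻¹)
    left-handed substrate + racemization catalyst ⇌ right-handed substrate + racemization catalyst, rate k3*[racemization catalyst]*[left-handed substrate] forward; the back reaction follows from the equilibrium constant (k = 25.6 M⁻¹ s⁻¹)
    coupling partner ⇌ dormant form (K = 0.805, k = 0.205 s⁻¹)
    free catalyst + added ligand ⇌ idle complex, settled at all times (K = 560 M⁻¹)

The forward half-life of left-handed substrate by racemization, 1.1 min, was shorter than the 30 min of the run. Between 15.0 min and 30 min the flask's mean κ was 0.0984 min⁻¹, so G gave eS = 3.57%. With 1.80 equiv of coupling partner, the neighbour held 0.212 of the flask's coupling partner in moles at 30.0 min, the dormant form not counted. Taking κ in proportion to it, G gave eS = 0.757% for that neighbour, which itself gave 0.795%.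

(The readings come from a simulation with made-up constants; the scatter is artificial.)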